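**Retrosynthetic overview**
- Target ⇐ hydrogenolysis of two phenolic benzyl ethers ⇐ one-pot hydride reduction of three acyl groups (auxiliary imide, methyl ester, ring ethyl ester) to the three CH2OH groups.
- Dihydrobenzofuran (the only ring formed, and formed last) ⇐ dirhodium-carbenoid C–H insertion of an aryldiazoacetate into its ortho ArO–CH2Ar ether, then C3 epimerisation to trans; the diazo ester ⇐ aryl iodide + ethyl diazoacetate (Pd).
- Key disconnection, the central C–C bond of the 2,3-dibenzylsuccinate: a chiral imide enolate (made by hydride conjugate addition to a cinnamoyl oxazolidinone) attacks an (R)-α-triflyloxy ester used as an enolonium equivalent. SN2 inversion plus auxiliary control set both butane stereocentres in one step.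
- Triflate ⇐ aryl Grignard + methyl (R)-glycidate; enoyl imide ⇐ 5-iodovanillin by Mitsunobu etherification and Horner–Wadsworth–Emmons olefination.

Assumption: the (R)-ligand catalyst Rh2(R-PTTL)4 is taken to give the (2S) ring carbon, from my recollection that the (S)-ligand catalyst gives the (2R) series; if the sense is the reverse on this substrate, Rh2(S-PTTL)4 is used and nothing else changes.

**Step 1**
Reactants: 1 1-(benzyloxy)-4-bromo-2-methoxybenzene; 2 methyl (2R)-oxirane-2-carboxylate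
Product: 4 methyl (2R)-3-[4-(benzyloxy)-3-methoxyphenyl]-2-hydroxypropanoate, via arylmagnesium bromide 3 (not isolated)
Conditions: Mg, THF, reflux; then CuI (10 mol%), 2, THF, −40 °C; 1 M HCl
Reagents that add atoms: none
Why: Copper-catalysed Grignard ring-opening of the glycidic ester occurs at the unsubstituted epoxide carbon faster than ester addition at low temperature, so the stereocentre of 2 is carried over untouched as the (R)-α-hydroxy ester.

**Step 2**
Reactants: 4 methyl (2R)-3-[4-(benzyloxy)-3-methoxyphenyl]-2-hydroxypropanoate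
Product: 5 methyl (2R)-3-[4-(benzyloxy)-3-methoxyphenyl]-2-[(trifluoromethanesulfonyl)oxy]propanoate
Conditions: Tf2O, 2,6-lutidine, CH2Cl2, −78 °C to 0 °C; used at once
Reagents that add atoms: trifluoromethanesulfonic anhydride O=S(=O)(OS(=O)(=O)C(F)(F)F)C(F)(F)F
Why: O-sulfonylation of the secondary alcohol breaks no bond at the stereocentre (retention) and makes the ester α-carbon electrophilic, while the adjacent ester disfavours ionisation and aryl participation so the configuration holds.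

**Step 3**
Reactants: 6 4-hydroxy-3-iodo-5-methoxybenzaldehyde (5-iodovanillin); 7 [4-(benzyloxy)-3-methoxyphenyl]methanol
Product: 8 4-{[4-(benzyloxy)-3-methoxyphenyl]methoxy}-3-iodo-5-methoxybenzaldehyde
Conditions: PPh3, DIAD, THF, 0 °C to rt
Reagents that add atoms: none
Why: Mitsunobu etherification of the acidic phenol with the primary benzylic alcohol gives the aryl benzyl ether whose OCH2 carbon later becomes C2 of the dihydrobenzofuran; no stereocentre is formed.

**Step 4**
Reactants: 9 (diethoxyphosphoryl)acetic acid; 10 (4S)-4-benzyl-1,3-oxazolidin-2-one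
Product: 12 diethyl {2-[(4S)-4-benzyl-2-oxo-1,3-oxazolidin-3-yl]-2-oxoethyl}phosphonate, via mixed pivalic anhydride 11 (not isolated)
Conditions: t-BuCOCl, Et3N, THF, −20 °C; then LiCl, 10, rt
Reagents that add atoms: none
Why: N-acylation of the oxazolidinone through the mixed pivalic anhydride (LiCl/Et3N activation) gives the auxiliary-bearing Horner–Wadsworth–Emmons reagent with the auxiliary stereocentre untouched.

**Step 5**
Reactants: 8 4-{[4-(benzyloxy)-3-methoxyphenyl]methoxy}-3-iodo-5-methoxybenzaldehyde; 12 diethyl {2-[(4S)-4-benzyl-2-oxo-1,3-oxazolidin-3-yl]-2-oxoethyl}phosphonate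
Product: 13 (4S)-4-benzyl-3-[(2E)-3-(4-{[4-(benzyloxy)-3-methoxyphenyl]methoxy}-3-iodo-5-methoxyphenyl)prop-2-enoyl]-1,3-oxazolidin-2-one
Conditions: LiCl, i-Pr2NEt, MeCN, rt
Reagents that add atoms: none
Why: Horner–Wadsworth–Emmons olefination under Masamune–Roush conditions gives the (E)-enoyl imide and is mild enough to leave the aryl iodide and benzyl ethers alone.

**Step 6 (key step)**
Reactants: 13 (4S)-4-benzyl-3-[(2E)-3-(4-{[4-(benzyloxy)-3-methoxyphenyl]methoxy}-3-iodo-5-methoxyphenyl)prop-2-enoyl]-1,3-oxazolidin-2-one; 5 methyl (2R)-3-[4-(benzyloxy)-3-methoxyphenyl]-2-[(trifluoromethanesulfonyl)oxy]propanoate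
Product: 15 methyl (2R,3R)-2-{[4-(benzyloxy)-3-methoxyphenyl]methyl}-3-[(4-{[4-(benzyloxy)-3-methoxyphenyl]methoxy}-3-iodo-5-methoxyphenyl)methyl]-4-[(4S)-4-benzyl-2-oxo-1,3-oxazolidin-3-yl]-4-oxobutanoate, via lithium Z-enolate 14 (not isolated)
Conditions: LiBH(s-Bu)3 (1.0 equiv), THF, −78 °C; then 5 (1.3 equiv), −78 to −20 °C
Reagents that add atoms: none
Why: Proposed new method: conjugate hydride addition to the s-cis enoyl imide gives the chelated lithium Z-enolate 14 without any amide base, and this enolate displaces the α-triflate of 5 (an ester α-carbon made electrophilic, i.e. an enolonium equivalent) by SN2 on the face opposite the auxiliary benzyl group, so the (S)-auxiliary fixes C3 as R and inversion of the (R)-triflate fixes C2 as R; the closest known reaction types are the Evans imide-enolate alkylation with α-triflyloxy esters to 2,3-disubstituted succinates and the trialkylborohydride reductive alkylation of enones and enoyl imides.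

**Step 7**
Reactants: 15 the iodo succinate from step 6; 16 ethyl diazoacetate
Product: 17 methyl (2R,3R)-2-{[4-(benzyloxy)-3-methoxyphenyl]methyl}-3-{[4-{[4-(benzyloxy)-3-methoxyphenyl]methoxy}-3-(1-diazo-2-ethoxy-2-oxoethyl)-5-methoxyphenyl]methyl}-4-[(4S)-4-benzyl-2-oxo-1,3-oxazolidin-3-yl]-4-oxobutanoate
Conditions: Pd(PPh3)4 (10 mol%), Et3N, n-Bu4NBr, MeCN, rt
Reagents that add atoms: none
Why: Palladium-catalysed cross-coupling of an aryl iodide with a diazoacetate (oxidative addition to zerovalent palladium, C-palladation of the deprotonated diazo ester, reductive elimination with the diazo group kept) installs the donor/acceptor diazo ester, and Et3N at rt does not epimerise the two succinate centres.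

**Step 8**
Reactants: 17 the aryldiazoacetate from step 7
Product: 19 ethyl (2S,3S)-2-[4-(benzyloxy)-3-methoxyphenyl]-5-[(2R,3R)-2-{[(4S)-4-benzyl-2-oxo-1,3-oxazolidin-3-yl]carbonyl}-3-{[4-(benzyloxy)-3-methoxyphenyl]methyl}-4-methoxy-4-oxobutyl]-7-methoxy-2,3-dihydro-1-benzofuran-3-carboxylate (trans), via cis-dihydrobenzofuran ester 18 (not isolated)
Conditions: dirhodium tetrakis[N-phthaloyl-(R)-tert-leucinate] Rh2(R-PTTL)4 (2 mol%), toluene, −60 °C; then DBU (0.5 equiv), rt
Reagents that add atoms: none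
Why: Intramolecular 1,5 C–H insertion of the dirhodium carbenoid into the activated benzylic ether C–H closes the dihydrofuran ring with the chiral carboxylate catalyst fixing C2 as S in the cis ester, and DBU then epimerises only the doubly activated C3–H (benzylic and α to the ester) to the thermodynamically favoured trans (2S,3S) ester.

**Step 9**
Reactants: 19 the trans-dihydrobenzofuran triacyl compound from step 8
Product: 20 (2R,3R)-2-{[4-(benzyloxy)-3-methoxyphenyl]methyl}-3-({(2S,3R)-2-[4-(benzyloxy)-3-methoxyphenyl]-3-(hydroxymethyl)-7-methoxy-2,3-dihydro-1-benzofuran-5-yl}methyl)butane-1,4-diol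
Conditions: LiAlH4 (excess), THF, 0 °C to rt; H2O, 15% aq NaOH work-up
Reagents that add atoms: none
Why: Exhaustive hydride reduction turns the imide, the methyl ester and the ring ethyl ester into the three primary alcohols in one operation and releases the auxiliary, with no stereocentre touched (the ring C3 descriptor changes from S to R only through the priority change).

**Step 10**
Reactants: 20 the bis(benzyl ether) triol from step 9
Product: 21 (2R,3R)-2-[(4-hydroxy-3-methoxyphenyl)methyl]-3-{[(2S,3R)-2-(4-hydroxy-3-methoxyphenyl)-3-(hydroxymethyl)-7-methoxy-2,3-dihydro-1-benzofuran-5-yl]methyl}butane-1,4-diol (CNP0256425.1)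
Conditions: H2 (1 atm), palladium on carbon (10% Pd/C), EtOAc–EtOH, rt, stopped after 2 equiv H2
Reagents that add atoms: none
Why: Catalytic hydrogenolysis cleaves the two aryl benzyl ethers much faster than the cyclic benzylic C2–O bond, freeing both phenols without touching any stereocentre.

**Compound list**
1 | 1-(benzyloxy)-4-bromo-2-methoxybenzene | COc1cc(Br)ccc1OCc1ccccc1 | starting material
2 | methyl (2R)-oxirane-2-carboxylate | COC(=O)[C@H]1CO1 | starting material
3 | [4-(benzyloxy)-3-methoxyphenyl]magnesium bromide | COc1cc([Mg]Br)ccc1OCc1ccccc1 | intermediate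
4 | methyl (2R)-3-[4-(benzyloxy)-3-methoxyphenyl]-2-hydroxypropanoate | COC(=O)[C@H](O)Cc1ccc(OCc2ccccc2)c(OC)c1 | intermediate
5 | methyl (2R)-3-[4-(benzyloxy)-3-methoxyphenyl]-2-[(trifluoromethanesulfonyl)oxy]propanoate | COC(=O)[C@H](OS(=O)(=O)C(F)(F)F)Cc1ccc(OCc2ccccc2)c(OC)c1 | intermediate
6 | 4-hydroxy-3-iodo-5-methoxybenzaldehyde | COc1cc(C=O)cc(I)c1O | starting material
7 | [4-(benzyloxy)-3-methoxyphenyl]methanol | COc1cc(CO)ccc1OCc1ccccc1 | starting material
8 | 4-{[4-(benzyloxy)-3-methoxyphenyl]methoxy}-3-iodo-5-methoxybenzaldehyde | COc1cc(C=O)cc(I)c1OCc1ccc(OCc2ccccc2)c(OC)c1 | intermediate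
9 | (diethoxyphosphoryl)acetic acid | CCOP(=O)(CC(=O)O)OCC | starting material
10 | (4S)-4-benzyl-1,3-oxazolidin-2-one | O=C1N[C@@H](Cc2ccccc2)CO1 | starting material
11 | (diethoxyphosphoryl)acetic pivalic anhydride | CCOP(=O)(CC(=O)OC(=O)C(C)(C)C)OCC | intermediate
12 | diethyl {2-[(4S)-4-benzyl-2-oxo-1,3-oxazolidin-3-yl]-2-oxoethyl}phosphonate | CCOP(=O)(CC(=O)N1[C@@H](Cc2ccccc2)COC1=O)OCC | intermediate
13 | (4S)-4-benzyl-3-[(2E)-3-(4-{[4-(benzyloxy)-3-methoxyphenyl]methoxy}-3-iodo-5-methoxyphenyl)prop-2-enoyl]-1,3-oxazolidin-2-one | O=C(/C=C/c1cc(OC)c(OCc2ccc(OCc3ccccc3)c(OC)c2)c(I)c1)N1[C@@H](Cc2ccccc2)COC1=O | intermediate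
14 | lithium (Z)-enolate of the saturated imide from 13 (enolate O cis to the CH2Ar group) | [Li]O/C(=C\Cc1cc(OC)c(OCc2ccc(OCc3ccccc3)c(OC)c2)c(I)c1)N1[C@@H](Cc2ccccc2)COC1=O | intermediate
15 | methyl (2R,3R)-2-{[4-(benzyloxy)-3-methoxyphenyl]methyl}-3-[(4-{[4-(benzyloxy)-3-methoxyphenyl]methoxy}-3-iodo-5-methoxyphenyl)methyl]-4-[(4S)-4-benzyl-2-oxo-1,3-oxazolidin-3-yl]-4-oxobutanoate | COc1cc(C[C@@H](C(=O)OC)[C@H](C(=O)N2[C@@H](Cc3ccccc3)COC2=O)Cc2cc(OC)c(OCc3ccc(OCc4ccccc4)c(OC)c3)c(I)c2)ccc1OCc1ccccc1 | intermediate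
16 | ethyl diazoacetate | CCOC(=O)C=[N+]=[N-] | starting material
17 | methyl (2R,3R)-2-{[4-(benzyloxy)-3-methoxyphenyl]methyl}-3-{[4-{[4-(benzyloxy)-3-methoxyphenyl]methoxy}-3-(1-diazo-2-ethoxy-2-oxoethyl)-5-methoxyphenyl]methyl}-4-[(4S)-4-benzyl-2-oxo-1,3-oxazolidin-3-yl]-4-oxobutanoate | COc1cc(C[C@@H](C(=O)OC)[C@H](C(=O)N2[C@@H](Cc3ccccc3)COC2=O)Cc2cc(OC)c(OCc3ccc(OCc4ccccc4)c(OC)c3)c(C(=[N+]=[N-])C(=O)OCC)c2)ccc1OCc1ccccc1 | intermediate
18 | cis ester: ethyl (2S,3R)-2-[4-(benzyloxy)-3-methoxyphenyl]-5-[(2R,3R)-2-{[(4S)-4-benzyl-2-oxo-1,3-oxazolidin-3-yl]carbonyl}-3-{[4-(benzyloxy)-3-methoxyphenyl]methyl}-4-methoxy-4-oxobutyl]-7-methoxy-2,3-dihydro-1-benzofuran-3-carboxylate | COc1cc(C[C@@H](C(=O)OC)[C@H](C(=O)N2[C@@H](Cc3ccccc3)COC2=O)Cc2cc(OC)c3c(c2)[C@@H](C(=O)OCC)[C@@H](c2ccc(OCc4ccccc4)c(OC)c2)O3)ccc1OCc1ccccc1 | intermediate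
19 | trans ester: ethyl (2S,3S)-2-[4-(benzyloxy)-3-methoxyphenyl]-5-[(2R,3R)-2-{[(4S)-4-benzyl-2-oxo-1,3-oxazolidin-3-yl]carbonyl}-3-{[4-(benzyloxy)-3-methoxyphenyl]methyl}-4-methoxy-4-oxobutyl]-7-methoxy-2,3-dihydro-1-benzofuran-3-carboxylate | COc1cc(C[C@@H](C(=O)OC)[C@H](C(=O)N2[C@@H](Cc3ccccc3)COC2=O)Cc2cc(OC)c3c(c2)[C@H](C(=O)OCC)[C@@H](c2ccc(OCc4ccccc4)c(OC)c2)O3)ccc1OCc1ccccc1 | intermediate
20 | (2R,3R)-2-{[4-(benzyloxy)-3-methoxyphenyl]methyl}-3-({(2S,3R)-2-[4-(benzyloxy)-3-methoxyphenyl]-3-(hydroxymethyl)-7-methoxy-2,3-dihydro-1-benzofuran-5-yl}methyl)butane-1,4-diol | COc1cc(C[C@@H](CO)[C@H](CO)Cc2cc(OC)c3c(c2)[C@H](CO)[C@@H](c2ccc(OCc4ccccc4)c(OC)c2)O3)ccc1OCc1ccccc1 | intermediate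
21 | (2R,3R)-2-[(4-hydroxy-3-methoxyphenyl)methyl]-3-{[(2S,3R)-2-(4-hydroxy-3-methoxyphenyl)-3-(hydroxymethyl)-7-methoxy-2,3-dihydro-1-benzofuran-5-yl]methyl}butane-1,4-diol | COc1cc(C[C@@H](CO)[C@H](CO)Cc2cc(OC)c3c(c2)[C@H](CO)[C@@H](c2ccc(O)c(OC)c2)O3)ccc1O | target

**Totals**
Total step count: 10. Longest linear sequence: 7 steps (steps 3, 5, 6, 7, 8, 9, 10; the branches through steps 1–2 and through step 4 are equally long or shorter).

**Three steps most likely to fail**

Step 6. The one-pot reductive alkylation may suffer from 1,2-reduction, hydride attack on the triflate, a sluggish borane-complexed enolate, or E2 loss of the triflate to the cinnamate. The fallback sets out from 13 and comes back at 15. Compound 13 is reduced in a separate operation with [(Ph3P)CuH]6 (5 mol%) and polymethylhydrosiloxane in toluene to the isolated saturated imide (4S)-4-benzyl-3-[3-(4-{[4-(benzyloxy)-3-methoxyphenyl]methoxy}-3-iodo-5-methoxyphenyl)propanoyl]-1,3-oxazolidin-2-one F1. Its lithium Z-enolate is then formed with LiN(SiMe3)2 in THF at −78 °C, free of borane and hydride, and alkylated with triflate 5 as a discrete Evans alkylation to give 15.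

Step 7. The palladium coupling of the hindered ortho-alkoxy aryl iodide with ethyl diazoacetate may stall or lose the diazo group. The fallback sets out from 15 and comes back at 17. Iodide 15 is coupled with the Reformatsky reagent BrZnCH2CO2Et (bis(dibenzylideneacetone)palladium Pd(dba)2, P(t-Bu)3, THF, rt) to the arylacetate methyl (2R,3R)-2-{[4-(benzyloxy)-3-methoxyphenyl]methyl}-3-{[4-{[4-(benzyloxy)-3-methoxyphenyl]methoxy}-3-(2-ethoxy-2-oxoethyl)-5-methoxyphenyl]methyl}-4-[(4S)-4-benzyl-2-oxo-1,3-oxazolidin-3-yl]-4-oxobutanoate F2. Regitz diazo transfer with 4-acetamidobenzenesulfonyl azide and DBU in MeCN then gives 17.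

Step 8. Catalyst control alone may give insufficient selectivity on this 7-methoxy substrate, or the DBU epimerisation may open the ring by β-elimination of the phenoxide. The fallback sets out from 15 and comes back at 20; it uses a chiral ester auxiliary matched with a prolinate catalyst to give the trans ring directly, with no base epimerisation.
- Aminolysis of ethyl (S)-lactate with neat pyrrolidine gives (2S)-2-hydroxy-1-(pyrrolidin-1-yl)propan-1-one F3.
- Bromoacetyl bromide and pyridine convert it into (2S)-1-oxo-1-(pyrrolidin-1-yl)propan-2-yl bromoacetate F4.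
- N,N'-Ditosylhydrazine and DBU give (2S)-1-oxo-1-(pyrrolidin-1-yl)propan-2-yl diazoacetate F5.
- Coupling of this diazoacetate with iodide 15 under the step 7 conditions gives the aryldiazoacetate (2S)-1-oxo-1-(pyrrolidin-1-yl)propan-2-yl ester corresponding to 17 F6.
- Dirhodium tetrakis[N-(4-dodecylbenzenesulfonyl)prolinate] Rh2(DOSP)4 (1 mol%, one enantiomer) in CH2Cl2 gives the trans-(2S,3S)-dihydrobenzofuran-3-carboxylic (2S)-1-oxo-1-(pyrrolidin-1-yl)propan-2-yl ester corresponding to 19 F7. The (S)-lactamide is taken, by analogy, to be the one for the (2S,3S) trans ester, and the enantiomer of the prolinate is chosen so that the pairing is matched.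
- LiAlH4 as in step 9 reduces it to 20.

**Further compounds**
F1 | step 6 | (4S)-4-benzyl-3-[3-(4-{[4-(benzyloxy)-3-methoxyphenyl]methoxy}-3-iodo-5-methoxyphenyl)propanoyl]-1,3-oxazolidin-2-one | O=C(CCc1cc(OC)c(OCc2ccc(OCc3ccccc3)c(OC)c2)c(I)c1)N1[C@@H](Cc2ccccc2)COC1=O
F2 | step 7 | methyl (2R,3R)-2-{[4-(benzyloxy)-3-methoxyphenyl]methyl}-3-{[4-{[4-(benzyloxy)-3-methoxyphenyl]methoxy}-3-(2-ethoxy-2-oxoethyl)-5-methoxyphenyl]methyl}-4-[(4S)-4-benzyl-2-oxo-1,3-oxazolidin-3-yl]-4-oxobutanoate | COc1cc(C[C@@H](C(=O)OC)[C@H](C(=O)N2[C@@H](Cc3ccccc3)COC2=O)Cc2cc(OC)c(OCc3ccc(OCc4ccccc4)c(OC)c3)c(CC(=O)OCC)c2)ccc1OCc1ccccc1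
F3 | step 8 | (2S)-2-hydroxy-1-(pyrrolidin-1-yl)propan-1-one | C[C@H](O)C(=O)N1CCCC1
F4 | step 8 | (2S)-1-oxo-1-(pyrrolidin-1-yl)propan-2-yl bromoacetate | C[C@H](OC(=O)CBr)C(=O)N1CCCC1
F5 | step 8 | (2S)-1-oxo-1-(pyrrolidin-1-yl)propan-2-yl diazoacetate | C[C@H](OC(=O)C=[N+]=[N-])C(=O)N1CCCC1
F6 | step 8 | aryldiazoacetate (2S)-1-oxo-1-(pyrrolidin-1-yl)propan-2-yl ester corresponding to 17 | COc1cc(C[C@@H](C(=O)OC)[C@H](C(=O)N2[C@@H](Cc3ccccc3)COC2=O)Cc2cc(OC)c(OCc3ccc(OCc4ccccc4)c(OC)c3)c(C(=[N+]=[N-])C(=O)O[C@@H](C)C(=O)N3CCCC3)c2)ccc1OCc1ccccc1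
F7 | step 8 | trans-(2S,3S)-dihydrobenzofuran-3-carboxylic (2S)-1-oxo-1-(pyrrolidin-1-yl)propan-2-yl ester corresponding to 19 | COc1cc(C[C@@H](C(=O)OC)[C@H](C(=O)N2[C@@H](Cc3ccccc3)COC2=O)Cc2cc(OC)c3c(c2)[C@H](C(=O)O[C@@H](C)C(=O)N2CCCC2)[C@@H](c2ccc(OCc4ccccc4)c(OC)c2)O3)ccc1OCc1ccccc1
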